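**Plan**
1. Retrosynthesis: benzyl ethers and acetates go last; the two upper C4–C8 bonds (unit 1→2, unit 2→3) are cut as flavan C4 cation/arene unions; the bond C4(unit 3)–C8(catechin) is cut together with C4–C4a and C3–O of ring C of unit 3.
2. This turns ring C of unit 3 into the five-membered ring O1–C2–C3–C4a–C8a of the cis-2,3-dihydrobenzofuran-3-carbaldehyde 10, whose formyl carbon is the future C4; 10 goes back to an aryldiazoacetate (C2–C3 bond by carbenoid C–H insertion) built on 3,5-bis(benzyloxy)phenol.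
3. Forward: 1 → 10 (six steps); 10, Ac2O and protected catechin 13 are joined in one flask with ring enlargement to dimer 16; two chain extensions with the epicatechin C4 electrophile 19 give trimer 20 and tetramer 21; methanolysis and hydrogenolysis finish.
4. Enabling feature: ring A of unit 3 is a phloroglucinol ether; its ipso carbon C4a is ortho to O1 and O5 and para to O7, so it migrates readily and stabilises a cation at C4, while the C3 oxygen can be handed over from C4 as an acetoxonium bridge.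
5. Stereochemistry: units 1, 2 and 4 come from (−)-epicatechin and (+)-catechin; in unit 3, C2 comes from the catalyst-controlled cis-selective C–H insertion, C3 from inversion during the 1,2-shift, and every C4 from arene attack anti to the C3 oxygen (3,4-trans, 4β).

Key step: step 9

Remark: compounds 1, 3, 11 and 17 are taken as commercial; the rhodium catalyst of step 4 is used in the form that induces the (2S,3R) sense.

**Step 1**
Reactants: 1 3,5-bis(benzyloxy)phenol
Product: 2 4,6-bis(benzyloxy)-1-benzofuran-2,3-dione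
Conditions: (COCl)2, CH2Cl2, 0 °C → reflux
Reagents that add atoms: oxalyl chloride, ClC(=O)C(=O)Cl
Why: O-acylation of the phenol and intramolecular Friedel–Crafts acylation at either of the two equivalent ortho carbons (the oxygen counterpart of the Stollé synthesis) closes the α-keto lactone, a reaction type known for 3,5-dialkoxyphenols.

**Step 2**
Reactants: 2 4,6-bis(benzyloxy)-1-benzofuran-2,3-dione; 3 3,4-bis(benzyloxy)benzyl chloride
Product: 5 methyl 2-{2,4-bis(benzyloxy)-6-{[3,4-bis(benzyloxy)phenyl]methoxy}phenyl}-2-oxoacetate, via hydroxy keto ester 4 (not isolated)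
Conditions: MeOH, K2CO3, 0 °C → rt; evaporate; 3, K2CO3, DMF, 50 °C
Reagents that add atoms: methanol, CO
Why: methanolysis of the activated lactone carbonyl frees the phenoxide, which is trapped by Williamson etherification, so that the future C2 and ring B sit on the oxygen ortho to the keto ester.

**Step 3**
Reactants: 5 keto ester
Product: 7 methyl 2-{2,4-bis(benzyloxy)-6-{[3,4-bis(benzyloxy)phenyl]methoxy}phenyl}-2-diazoacetate, via tosylhydrazone 6 (not isolated)
Conditions: TsNHNH2, MeOH, 50 °C; then DBU, CH2Cl2, 0 °C → rt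
Reagents that add atoms: 4-methylbenzenesulfonohydrazide, Cc1ccc(cc1)S(=O)(=O)NN
Why: condensation of the α-keto ester with the sulfonyl hydrazide and base-induced loss of sulfinate (Bamford–Stevens-type diazo synthesis) is the standard route to aryldiazoacetates.

**Step 4**
Reactants: 7 aryldiazoacetate
Product: 8 methyl (2S,3R)-4,6-bis(benzyloxy)-2-[3,4-bis(benzyloxy)phenyl]-2,3-dihydro-1-benzofuran-3-carboxylate (cis)
Conditions: Rh2(PTTL)4 (dirhodium tetrakis[N-phthaloyl-tert-leucinate], 1 mol %, whichever antipode gives the (2S,3R) product), toluene, −60 °C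
Reagents that add atoms: none
Why: intramolecular carbenoid 1,5-C–H insertion of aryldiazoacetates into ortho benzylic ether C–H bonds with N-phthaloyl amino acid dirhodium catalysts is known to give cis-2-aryl-2,3-dihydrobenzofuran-3-carboxylates, both stereocentres (2S,3R) being set by the chiral catalyst in the concerted insertion, and the alkoxy-activated C–H of the 3,4-bis(benzyloxy)benzyl ether should react in preference to the plain benzyl ether at the other ortho oxygen.

**Step 5**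
Reactants: 8 cis ester
Product: 9 [(2S,3S)-4,6-bis(benzyloxy)-2-[3,4-bis(benzyloxy)phenyl]-2,3-dihydro-1-benzofuran-3-yl]methanol (cis)
Conditions: i-Bu2AlH, CH2Cl2, −78 °C; aq. potassium sodium tartrate
Reagents that add atoms: none
Why: non-basic hydride reduction of the ester at low temperature gives the primary alcohol without enolisation or retro-oxa-Michael opening, so the cis relationship is kept.

**Step 6**
Reactants: 9 cis alcohol
Product: 10 (2S,3R)-4,6-bis(benzyloxy)-2-[3,4-bis(benzyloxy)phenyl]-2,3-dihydro-1-benzofuran-3-carbaldehyde (cis)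
Conditions: Dess–Martin oxidation (1,1,1-triacetoxy-1,1-dihydro-1,2-benziodoxol-3(1H)-one), pyridine, CH2Cl2, 0 °C; used at once
Reagents that add atoms: none
Why: the buffered Dess–Martin oxidation is mild enough to give the α-aryl aldehyde without epimerisation of the cis centre, provided the product is used directly.

**Step 7**
Reactants: 11 (+)-catechin
Product: 12 5,7,3',4'-tetra-O-benzyl-(+)-catechin
Conditions: BnBr, K2CO3, DMF, 0 °C → rt
Reagents that add atoms: benzyl bromide, BrCc1ccccc1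
Why: Williamson benzylation takes the four phenols, which are far more acidic than the secondary 3-OH, and leaves the stereocentres untouched.

**Step 8**
Reactants: 12 tetra-O-benzylcatechin
Product: 13 3-O-acetyl-5,7,3',4'-tetra-O-benzyl-(+)-catechin
Conditions: Ac2O, pyridine, DMAP (cat.), CH2Cl2, rt
Reagents that add atoms: acetic anhydride, CC(=O)OC(C)=O
Why: DMAP-catalysed acetylation caps the 3-OH so that the nucleophile is inert to Ac2O/TMSOTf in the next step.

**Step 9**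
Reactants: 10 cis aldehyde; 13 3-O-acetyl-tetra-O-benzylcatechin
Product: 16 3-O-acetyl-5,7,3',4'-tetra-O-benzylepicatechin-(4β→8)-3-O-acetyl-5,7,3',4'-tetra-O-benzylcatechin, via gem-diacetate 14 (not isolated), via flavan-3,4-diyl diacetate 15 (not isolated)
Conditions: Ac2O (1.1 equiv), TMSOTf (0.2 equiv), CH2Cl2, −78 °C, 20 min; then 13 (3 equiv), −78 → −40 °C; Et3N
Reagents that add atoms: acetic anhydride, CC(=O)OC(C)=O
Why: Proposed new method: TMSOTf/Ac2O turn the aldehyde into the gem-diacetate 14, whose ionisation to the α-acetoxy carbenium ion is assisted by the ipso carbon C4a of ring A, which shifts from C3 to the exocyclic carbon through a spiro arenium (phenonium) ion while the acetoxy group on that carbon captures C3 from the rear as a 1,3-dioxolan-2-ylium ion; this opens to the 3-acetoxy C4 benzylic cation (resting as diacetate 15), which is attacked by C8 of 13. The closest known reaction types are aryl-assisted solvolysis with 1,2-aryl shift (the ring contraction of 3-activated catechins to 2,3-dihydrobenzofurans is the same shift in reverse), the acid-catalysed aldehyde–ketone rearrangement, acyloxonium neighbouring-group participation and the TMSOTf-mediated C4 arylation of 3-O-acyl-4-oxyflavans. Ring C (O1, C2, C3, C4, C4a, C8a) is not closed by cyclisation but by enlargement of the five-membered ring O1–C2–C3–C4a–C8a, the former formyl carbon being inserted between C3 and C4a (Wagner–Meerwein/semipinacol-type 1,2-shift). C2 is carried over unchanged from 10, C3 is inverted because the acetoxy oxygen enters anti to the departing C4a so that the cis aldehyde gives the 2,3-cis ester, and C4 is set by attack of the arene anti to the 3-acetoxy group (acetoxonium shielding), giving 3,4-trans (4β). The step needs aryl migration to outrun 1,2-hydride shift and enolisation (secured by the threefold oxygen-activated ring A as neighbouring group, by the internal acetoxy group that can reach only C3, and by the low temperature), C8 rather than C6 attack on 13 (the known preference of benzylated catechin) and mono-addition (13 in excess, added after 10 has been consumed).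

**Step 10**
Reactants: 17 (−)-epicatechin
Product: 18 5,7,3',4'-tetra-O-benzyl-(−)-epicatechin
Conditions: BnBr, K2CO3, DMF, 0 °C → rt
Reagents that add atoms: benzyl bromide, BrCc1ccccc1
Why: Williamson benzylation of the four phenols as in step 7, with no change at the stereocentres.

**Step 11**
Reactants: 18 tetra-O-benzylepicatechin
Product: 19 4β-(2-ethoxyethoxy)-5,7,3',4'-tetra-O-benzyl-(−)-epicatechin
Conditions: DDQ, 2-ethoxyethanol, CH2Cl2, rt
Reagents that add atoms: 2-ethoxyethanol, CCOCCO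
Why: DDQ abstracts hydride from the doubly activated C4–H and the alcohol traps the quinone-methide-type cation anti to 3-OH (oxidative C–H etherification known for benzylated flavan-3-ols), giving the 4β ether.

**Step 12**
Reactants: 16 dimer diacetate; 19 epicatechin C4 electrophile
Product: 20 5,7,3',4'-tetra-O-benzylepicatechin-(4β→8)-3-O-acetyl-5,7,3',4'-tetra-O-benzylepicatechin-(4β→8)-3-O-acetyl-5,7,3',4'-tetra-O-benzylcatechin
Conditions: 16 (2.5 equiv), TMSOTf (0.2 equiv), CH2Cl2, −78 °C; Et3N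
Reagents that add atoms: none
Why: TMSOTf ionises the C4 ether and the cation is taken by the most nucleophilic and least hindered position, C8 of the upper unit of 16, anti to the 3-hydroxy group (Lewis-acid-mediated Friedel–Crafts-type flavan coupling), which sets 4β.

**Step 13**
Reactants: 20 trimer; 19 epicatechin C4 electrophile
Product: 21 5,7,3',4'-tetra-O-benzylepicatechin-(4β→8)-5,7,3',4'-tetra-O-benzylepicatechin-(4β→8)-3-O-acetyl-5,7,3',4'-tetra-O-benzylepicatechin-(4β→8)-3-O-acetyl-5,7,3',4'-tetra-O-benzylcatechin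
Conditions: 20 (2.5 equiv), TMSOTf (0.2 equiv), CH2Cl2, −78 °C; Et3N
Reagents that add atoms: none
Why: the same Lewis-acid-mediated coupling as in step 12 should extend the chain at C8 of the upper unit of 20 with 3,4-trans (4β) attack.

**Step 14**
Reactants: 21 tetramer diacetate
Product: 22 5,7,3',4'-tetra-O-benzylepicatechin-(4β→8)-5,7,3',4'-tetra-O-benzylepicatechin-(4β→8)-5,7,3',4'-tetra-O-benzylepicatechin-(4β→8)-5,7,3',4'-tetra-O-benzylcatechin (hexadeca-O-benzyl ether of the target; four free 3-OH)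
Conditions: NaOMe, MeOH–THF, 40 °C
Reagents that add atoms: none
Why: Zemplén transesterification removes the two acetates, while benzyl ethers, interflavan bonds and stereocentres are inert to methoxide.

**Step 15**
Reactants: 22 hexadeca-O-benzyl tetramer
Product: 23 epicatechin-(4β→8)-epicatechin-(4β→8)-epicatechin-(4β→8)-catechin (the target)
Conditions: H2 (1 atm), Pd(OH)2/C, THF–MeOH–H2O, rt
Reagents that add atoms: none
Why: hydrogenolysis cleaves the sixteen benzyl ethers without touching any stereocentre or the interflavan bonds.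

**Compound list**
1 | 3,5-bis(benzyloxy)phenol | Oc1cc(OCc2ccccc2)cc(OCc2ccccc2)c1 | starting material
2 | 4,6-bis(benzyloxy)-1-benzofuran-2,3-dione | O=C1Oc2cc(OCc3ccccc3)cc(OCc3ccccc3)c2C1=O | intermediate
3 | 3,4-bis(benzyloxy)benzyl chloride | ClCc1ccc(OCc2ccccc2)c(OCc2ccccc2)c1 | starting material
4 | methyl 2-[2,4-bis(benzyloxy)-6-hydroxyphenyl]-2-oxoacetate | COC(=O)C(=O)c1c(O)cc(OCc2ccccc2)cc1OCc1ccccc1 | intermediate (not isolated)
5 | methyl 2-{2,4-bis(benzyloxy)-6-{[3,4-bis(benzyloxy)phenyl]methoxy}phenyl}-2-oxoacetate | COC(=O)C(=O)c1c(OCc2ccc(OCc3ccccc3)c(OCc3ccccc3)c2)cc(OCc2ccccc2)cc1OCc1ccccc1 | intermediate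
6 | tosylhydrazone of 5 (mixture of C=N isomers) | COC(=O)C(=NNS(=O)(=O)c1ccc(C)cc1)c1c(OCc2ccc(OCc3ccccc3)c(OCc3ccccc3)c2)cc(OCc2ccccc2)cc1OCc1ccccc1 | intermediate (not isolated)
7 | methyl 2-{2,4-bis(benzyloxy)-6-{[3,4-bis(benzyloxy)phenyl]methoxy}phenyl}-2-diazoacetate | COC(=O)C(=[N+]=[N-])c1c(OCc2ccc(OCc3ccccc3)c(OCc3ccccc3)c2)cc(OCc2ccccc2)cc1OCc1ccccc1 | intermediate
8 | methyl (2S,3R)-4,6-bis(benzyloxy)-2-[3,4-bis(benzyloxy)phenyl]-2,3-dihydro-1-benzofuran-3-carboxylate (cis) | O1[C@H](c2ccc(OCc3ccccc3)c(OCc3ccccc3)c2)[C@H](C(=O)OC)c2c(OCc3ccccc3)cc(OCc3ccccc3)cc12 | intermediate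
9 | [(2S,3S)-4,6-bis(benzyloxy)-2-[3,4-bis(benzyloxy)phenyl]-2,3-dihydro-1-benzofuran-3-yl]methanol (cis) | O1[C@H](c2ccc(OCc3ccccc3)c(OCc3ccccc3)c2)[C@H](CO)c2c(OCc3ccccc3)cc(OCc3ccccc3)cc12 | intermediate
10 | (2S,3R)-4,6-bis(benzyloxy)-2-[3,4-bis(benzyloxy)phenyl]-2,3-dihydro-1-benzofuran-3-carbaldehyde (cis) | O1[C@H](c2ccc(OCc3ccccc3)c(OCc3ccccc3)c2)[C@H](C=O)c2c(OCc3ccccc3)cc(OCc3ccccc3)cc12 | intermediate
11 | (+)-catechin | Oc1cc(O)c2c(c1)O[C@H](c1ccc(O)c(O)c1)[C@@H](O)C2 | starting material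
12 | 5,7,3',4'-tetra-O-benzyl-(+)-catechin | c1ccccc1COc1cc(OCc3ccccc3)c2c(c1)O[C@H](c1ccc(OCc3ccccc3)c(OCc3ccccc3)c1)[C@@H](O)C2 | intermediate
13 | 3-O-acetyl-5,7,3',4'-tetra-O-benzyl-(+)-catechin | c1ccccc1COc1cc(OCc3ccccc3)c2c(c1)O[C@H](c1ccc(OCc3ccccc3)c(OCc3ccccc3)c1)[C@@H](OC(C)=O)C2 | intermediate
14 | [(2S,3R)-4,6-bis(benzyloxy)-2-[3,4-bis(benzyloxy)phenyl]-2,3-dihydro-1-benzofuran-3-yl]methylene diacetate (cis) | O1[C@H](c2ccc(OCc3ccccc3)c(OCc3ccccc3)c2)[C@H](C(OC(C)=O)OC(C)=O)c2c(OCc3ccccc3)cc(OCc3ccccc3)cc12 | intermediate (not isolated)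
15 | 3-O-acetyl-4β-acetoxy-5,7,3',4'-tetra-O-benzyl-(−)-epicatechin (2,3-cis-3,4-trans flavan-3,4-diyl diacetate) | c1ccccc1COc1cc(OCc3ccccc3)c2c(c1)O[C@H](c1ccc(OCc3ccccc3)c(OCc3ccccc3)c1)[C@H](OC(C)=O)[C@H]2OC(C)=O | intermediate (not isolated)
16 | 3-O-acetyl-5,7,3',4'-tetra-O-benzylepicatechin-(4β→8)-3-O-acetyl-5,7,3',4'-tetra-O-benzylcatechin | c1ccccc1COc1cc(OCc3ccccc3)c2c(c1)O[C@H](c1ccc(OCc3ccccc3)c(OCc3ccccc3)c1)[C@H](OC(C)=O)[C@H]2c1c(OCc3ccccc3)cc(OCc3ccccc3)c2c1O[C@H](c1ccc(OCc3ccccc3)c(OCc3ccccc3)c1)[C@@H](OC(C)=O)C2 | intermediate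
17 | (−)-epicatechin | Oc1cc(O)c2c(c1)O[C@H](c1ccc(O)c(O)c1)[C@H](O)C2 | starting material
18 | 5,7,3',4'-tetra-O-benzyl-(−)-epicatechin | c1ccccc1COc1cc(OCc3ccccc3)c2c(c1)O[C@H](c1ccc(OCc3ccccc3)c(OCc3ccccc3)c1)[C@H](O)C2 | intermediate
19 | 4β-(2-ethoxyethoxy)-5,7,3',4'-tetra-O-benzyl-(−)-epicatechin | c1ccccc1COc1cc(OCc3ccccc3)c2c(c1)O[C@H](c1ccc(OCc3ccccc3)c(OCc3ccccc3)c1)[C@H](O)[C@H]2OCCOCC | intermediate
20 | trimer: tetra-O-benzylepicatechin-(4β→8)-3-O-acetyl-tetra-O-benzylepicatechin-(4β→8)-3-O-acetyl-tetra-O-benzylcatechin | c1ccccc1COc1cc(OCc3ccccc3)c2c(c1)O[C@H](c1ccc(OCc3ccccc3)c(OCc3ccccc3)c1)[C@H](O)[C@H]2c1c(OCc3ccccc3)cc(OCc3ccccc3)c2c1O[C@H](c1ccc(OCc3ccccc3)c(OCc3ccccc3)c1)[C@H](OC(C)=O)[C@H]2c1c(OCc3ccccc3)cc(OCc3ccccc3)c2c1O[C@H](c1ccc(OCc3ccccc3)c(OCc3ccccc3)c1)[C@@H](OC(C)=O)C2 | intermediate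
21 | tetramer diacetate: tetra-O-benzylepicatechin-(4β→8)-tetra-O-benzylepicatechin-(4β→8)-3-O-acetyl-tetra-O-benzylepicatechin-(4β→8)-3-O-acetyl-tetra-O-benzylcatechin | c1ccccc1COc1cc(OCc3ccccc3)c2c(c1)O[C@H](c1ccc(OCc3ccccc3)c(OCc3ccccc3)c1)[C@H](O)[C@H]2c1c(OCc3ccccc3)cc(OCc3ccccc3)c2c1O[C@H](c1ccc(OCc3ccccc3)c(OCc3ccccc3)c1)[C@H](O)[C@H]2c1c(OCc3ccccc3)cc(OCc3ccccc3)c2c1O[C@H](c1ccc(OCc3ccccc3)c(OCc3ccccc3)c1)[C@H](OC(C)=O)[C@H]2c1c(OCc3ccccc3)cc(OCc3ccccc3)c2c1O[C@H](c1ccc(OCc3ccccc3)c(OCc3ccccc3)c1)[C@@H](OC(C)=O)C2 | intermediate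
22 | hexadeca-O-benzyl tetramer: tetra-O-benzylepicatechin-(4β→8)-tetra-O-benzylepicatechin-(4β→8)-tetra-O-benzylepicatechin-(4β→8)-tetra-O-benzylcatechin (four free 3-OH) | c1ccccc1COc1cc(OCc3ccccc3)c2c(c1)O[C@H](c1ccc(OCc3ccccc3)c(OCc3ccccc3)c1)[C@H](O)[C@H]2c1c(OCc3ccccc3)cc(OCc3ccccc3)c2c1O[C@H](c1ccc(OCc3ccccc3)c(OCc3ccccc3)c1)[C@H](O)[C@H]2c1c(OCc3ccccc3)cc(OCc3ccccc3)c2c1O[C@H](c1ccc(OCc3ccccc3)c(OCc3ccccc3)c1)[C@H](O)[C@H]2c1c(OCc3ccccc3)cc(OCc3ccccc3)c2c1O[C@H](c1ccc(OCc3ccccc3)c(OCc3ccccc3)c1)[C@@H](O)C2 | intermediate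
23 | epicatechin-(4β→8)-epicatechin-(4β→8)-epicatechin-(4β→8)-catechin | Oc1cc(O)c2c(c1)O[C@H](c1ccc(O)c(O)c1)[C@H](O)[C@H]2c1c(O)cc(O)c2c1O[C@H](c1ccc(O)c(O)c1)[C@H](O)[C@H]2c1c(O)cc(O)c2c1O[C@H](c1ccc(O)c(O)c1)[C@H](O)[C@H]2c1c(O)cc(O)c2c1O[C@H](c1ccc(O)c(O)c1)[C@@H](O)C2 | target

**Count**
Total: 15 steps. Longest linear sequence: 11 steps (steps 1–6, 9, 12, 13, 14, 15).

**Steps most likely to fail**

Step 9. What may go wrong: 1,2-hydride shift or enolisation of the acetoxy carbenium ion may outrun the aryl shift, the phenonium ion may collapse back to the five-membered ring, or the cation may self-condense with ring A of unreacted material. The fallback gives up the ring enlargement and takes unit 3 from (−)-epicatechin by precedented steps; it sets out from 19 and 13 and comes back at 16. The free 3-OH of 19 is acetylated (Ac2O, pyridine, DMAP, CH2Cl2, rt) to 3-O-acetyl-4β-(2-ethoxyethoxy)-5,7,3',4'-tetra-O-benzyl-(−)-epicatechin F1. TMSOTf-catalysed condensation of F1 with excess 13 (CH2Cl2, −78 °C) then gives 16 by attack of C8 of 13 anti to the 3-acetoxy group.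

Step 4. What may go wrong: insertion into the competing benzyl ether C–H at the other ortho oxygen, and insufficient cis- or enantioselectivity with the doubly ortho-substituted aryl carbenoid. The fallback sets out from phenol 1 and comes back at 8, without a carbenoid. Still–Gennari olefination of commercial 3,4-bis(benzyloxy)benzaldehyde (methyl bis(2,2,2-trifluoroethyl)phosphonoacetate, KN(SiMe3)2, 18-crown-6, THF, −78 °C) gives methyl (2Z)-3-[3,4-bis(benzyloxy)phenyl]prop-2-enoate F2. Jacobsen–Katsuki epoxidation ((salen)MnCl with trivalent manganese, salen = N,N'-bis(3,5-di-tert-butylsalicylidene)-1,2-cyclohexanediamine dianion, in the enantiomeric form that gives the (2S,3S) product; NaOCl) gives the cis-glycidate methyl (2S,3S)-3-[3,4-bis(benzyloxy)phenyl]oxirane-2-carboxylate F3. The phenoxide of 1 (Cs2CO3, DMF) opens the epoxide at the benzylic carbon with inversion to methyl (2S,3R)-3-[3,5-bis(benzyloxy)phenoxy]-3-[3,4-bis(benzyloxy)phenyl]-2-hydroxypropanoate F4. Triflation (Tf2O, 2,6-lutidine, −78 °C) gives methyl (2S,3R)-3-[3,5-bis(benzyloxy)phenoxy]-3-[3,4-bis(benzyloxy)phenyl]-2-(trifluoromethylsulfonyloxy)propanoate F5. Intramolecular Friedel–Crafts alkylation of the ortho carbon of the phloroglucinol ring by the α-triflyloxy ester (SN2 with inversion, 5-exo-tet; 2,6-di-tert-butylpyridine, CH2Cl2, 0 °C) closes the cis-dihydrobenzofuran 8.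

Step 13. What may go wrong: loss of regiocontrol (attack at C6 positions) and chain growth past the tetramer, because the product is as nucleophilic as the trimer and the electrophile can condense with itself. The fallback sets out from 18 and 20 and comes back at 23. Compound 18 is brominated at C8 (NBS, CH2Cl2, −20 °C) to 8-bromo-5,7,3',4'-tetra-O-benzyl-(−)-epicatechin F6, whose ring A can no longer act as a nucleophile. DDQ and 2-ethoxyethanol (CH2Cl2, rt) give 8-bromo-4β-(2-ethoxyethoxy)-5,7,3',4'-tetra-O-benzyl-(−)-epicatechin F7. Near-equimolar TMSOTf-mediated condensation of F7 with 20 gives the C8-capped tetramer, 8-bromo-tetra-O-benzylepicatechin-(4β→8)-tetra-O-benzylepicatechin-(4β→8)-3-O-acetyl-tetra-O-benzylepicatechin-(4β→8)-3-O-acetyl-tetra-O-benzylcatechin F8. NaOMe in MeOH–THF removes the acetates to give 8-bromo-tetra-O-benzylepicatechin-(4β→8)-tetra-O-benzylepicatechin-(4β→8)-tetra-O-benzylepicatechin-(4β→8)-tetra-O-benzylcatechin F9. Hydrogenolysis over Pd(OH)2/C with Et3N removes the sixteen benzyl groups and the bromine and gives 23.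

**Further compounds**
F1 | step 9 | 3-O-acetyl-4β-(2-ethoxyethoxy)-5,7,3',4'-tetra-O-benzyl-(−)-epicatechin | c1ccccc1COc1cc(OCc3ccccc3)c2c(c1)O[C@H](c1ccc(OCc3ccccc3)c(OCc3ccccc3)c1)[C@H](OC(C)=O)[C@H]2OCCOCC
F2 | step 4 | methyl (2Z)-3-[3,4-bis(benzyloxy)phenyl]prop-2-enoate | COC(=O)/C=C\c1ccc(OCc2ccccc2)c(OCc2ccccc2)c1
F3 | step 4 | methyl (2S,3S)-3-[3,4-bis(benzyloxy)phenyl]oxirane-2-carboxylate (cis) | O1[C@@H](c2ccc(OCc3ccccc3)c(OCc3ccccc3)c2)[C@H]1C(=O)OC
F4 | step 4 | methyl (2S,3R)-3-[3,5-bis(benzyloxy)phenoxy]-3-[3,4-bis(benzyloxy)phenyl]-2-hydroxypropanoate | c1c(OCc2ccccc2)cc(OCc2ccccc2)cc1O[C@H](c1ccc(OCc2ccccc2)c(OCc2ccccc2)c1)[C@@H](C(=O)OC)O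
F5 | step 4 | methyl (2S,3R)-3-[3,5-bis(benzyloxy)phenoxy]-3-[3,4-bis(benzyloxy)phenyl]-2-(trifluoromethylsulfonyloxy)propanoate | c1c(OCc2ccccc2)cc(OCc2ccccc2)cc1O[C@H](c1ccc(OCc2ccccc2)c(OCc2ccccc2)c1)[C@@H](C(=O)OC)OS(=O)(=O)C(F)(F)F
F6 | step 13 | 8-bromo-5,7,3',4'-tetra-O-benzyl-(−)-epicatechin | c1ccccc1COc1cc(OCc3ccccc3)c2c(c1Br)O[C@H](c1ccc(OCc3ccccc3)c(OCc3ccccc3)c1)[C@H](O)C2
F7 | step 13 | 8-bromo-4β-(2-ethoxyethoxy)-5,7,3',4'-tetra-O-benzyl-(−)-epicatechin | c1ccccc1COc1cc(OCc3ccccc3)c2c(c1Br)O[C@H](c1ccc(OCc3ccccc3)c(OCc3ccccc3)c1)[C@H](O)[C@H]2OCCOCC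
F8 | step 13 | 8-bromo tetramer diacetate (C8-capped analogue of 21) | c1ccccc1COc1cc(OCc3ccccc3)c2c(c1Br)O[C@H](c1ccc(OCc3ccccc3)c(OCc3ccccc3)c1)[C@H](O)[C@H]2c1c(OCc3ccccc3)cc(OCc3ccccc3)c2c1O[C@H](c1ccc(OCc3ccccc3)c(OCc3ccccc3)c1)[C@H](O)[C@H]2c1c(OCc3ccccc3)cc(OCc3ccccc3)c2c1O[C@H](c1ccc(OCc3ccccc3)c(OCc3ccccc3)c1)[C@H](OC(C)=O)[C@H]2c1c(OCc3ccccc3)cc(OCc3ccccc3)c2c1O[C@H](c1ccc(OCc3ccccc3)c(OCc3ccccc3)c1)[C@@H](OC(C)=O)C2
F9 | step 13 | 8-bromo hexadeca-O-benzyl tetramer (C8-capped analogue of 22) | c1ccccc1COc1cc(OCc3ccccc3)c2c(c1Br)O[C@H](c1ccc(OCc3ccccc3)c(OCc3ccccc3)c1)[C@H](O)[C@H]2c1c(OCc3ccccc3)cc(OCc3ccccc3)c2c1O[C@H](c1ccc(OCc3ccccc3)c(OCc3ccccc3)c1)[C@H](O)[C@H]2c1c(OCc3ccccc3)cc(OCc3ccccc3)c2c1O[C@H](c1ccc(OCc3ccccc3)c(OCc3ccccc3)c1)[C@H](O)[C@H]2c1c(OCc3ccccc3)cc(OCc3ccccc3)c2c1O[C@H](c1ccc(OCc3ccccc3)c(OCc3ccccc3)c1)[C@@H](O)C2
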